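Ring B (the dihydropyranone; chromanone numbering) is cut at C3–C2 and C4–C4a, which leaves an ortho-bromoaryl acetate and a pyronylacetyl chloride. In one flask, bromine–lithium exchange at C4a makes the acetyl group jump from O1 to C4a (anionic ortho-Fries shift), and the methyl ketone so formed is enolised and acylated at C3 by the acid chloride. The step exploits the ortho relation between O1 on C8a and the C4 carbonyl on C4a, and the 1,3-relation of the C4 and C2 carbonyl carbons across the C3 methylene; after debenzylation O1 closes ring B as the C2 hemiketal. The precursor is 5-(benzyloxy)-2-bromo-3-(3-methylbutyl)phenyl acetate.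

Key step: step 7

Assumption: the C2 hemiketal is taken to be configurationally persistent under neutral, aprotic conditions at or below room temperature (ring–chain tautomerism needs acid or base), so acid and base are kept away once C2 has formed in step 8. The C2 descriptor of the target is (R).

Step 1
Reactants: 1 3,5-bis(benzyloxy)benzyl bromide; 2 isobutylmagnesium bromide
Product: 3 1,3-bis(benzyloxy)-5-(3-methylbutyl)benzene
Conditions: Li2CuCl4 (3 mol%), THF, −20 → 0 °C
Reagents that add atoms: none
Why: Copper-catalysed sp3–sp3 cross-coupling of a benzylic bromide with a primary alkyl Grignard reagent (Kochi coupling) is fast at low temperature, leaves the benzyl ethers untouched and forms no stereocentre.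

Step 2
Reactants: 3 1,3-bis(benzyloxy)-5-(3-methylbutyl)benzene
Product: 5 3-(benzyloxy)-5-(3-methylbutyl)phenyl acetate, via sodium phenoxide 4 (not isolated)
Conditions: NaSEt (1.3 equiv), DMF, 110 °C; then Ac2O (2 equiv), 0 °C → rt
Reagents that add atoms: acetic anhydride, CC(=O)OC(C)=O
Why: Thiolate SN2 dealkylation at a benzylic carbon should stop after one ether because the phenoxide formed makes the second aryloxide a much poorer leaving group, and the phenoxide is then O-acetylated in the same flask (acylation with an anhydride).

Step 3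
Reactants: 5 3-(benzyloxy)-5-(3-methylbutyl)phenyl acetate
Product: 6 5-(benzyloxy)-2-bromo-3-(3-methylbutyl)phenyl acetate
Conditions: NBS (1.05 equiv), MeCN, 0 °C → rt, dark
Reagents that add atoms: N-bromosuccinimide, O=C1CCC(=O)N1Br
Why: Electrophilic aromatic bromination with NBS in MeCN should go para to the strongest donor (the benzyloxy group), a carbon that is also ortho to the acetoxy and alkyl groups, so all three substituents direct to the future C4a.

Step 4
Reactants: 7 4-hydroxy-6-methyl-2H-pyran-2-one
Product: 8 4-(benzyloxy)-6-methyl-2H-pyran-2-one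
Conditions: BnBr (1.1 equiv), K2CO3 (1.5 equiv), DMF, rt
Reagents that add atoms: benzyl bromide, BrCc1ccccc1
Why: Williamson-type O-alkylation of the vinylogous acid at its 4-oxygen masks the acidic pyrone hydroxyl as a benzyl ether that later falls off together with the aryl benzyl ether.

Step 5
Reactants: 8 4-(benzyloxy)-6-methyl-2H-pyran-2-one
Product: 10 [4-(benzyloxy)-2-oxo-2H-pyran-6-yl]acetic acid, via lithiated pyrone 9 (not isolated)
Conditions: LiN(i-Pr)2 (1.1 equiv), THF, −78 °C; cannulated onto CO2 (s)/THF, −78 °C; cold 1 M HCl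
Reagents that add atoms: carbon dioxide, O=C=O
Why: Kinetic lateral (vinylogous) deprotonation of the 6-methyl group gives a dienolate-type anion whose carboxylation by inverse addition to excess CO2 limits proton transfer from the product carboxylate.

Step 6
Reactants: 10 [4-(benzyloxy)-2-oxo-2H-pyran-6-yl]acetic acid
Product: 11 [4-(benzyloxy)-2-oxo-2H-pyran-6-yl]acetyl chloride
Conditions: (COCl)2 (1.2 equiv), DMF (cat.), CH2Cl2, 0 °C → rt; evaporated cold, used at once
Reagents that add atoms: oxalyl chloride, ClC(=O)C(=O)Cl
Why: Acid chloride formation through the Vilsmeier-type chloroiminium from oxalyl chloride and catalytic DMF runs cold enough to keep the enolisable acyl chloride from ketene dimerisation.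

Step 7
Reactants: 6 5-(benzyloxy)-2-bromo-3-(3-methylbutyl)phenyl acetate; 11 [4-(benzyloxy)-2-oxo-2H-pyran-6-yl]acetyl chloride
Product: 15 1-[4-(benzyloxy)-2-hydroxy-6-(3-methylbutyl)phenyl]-4-[4-(benzyloxy)-2-oxo-2H-pyran-6-yl]butane-1,3-dione, via aryllithium 12 (not isolated), via lithium acetylphenoxide 13 (not isolated), via dilithium enolate 14 (not isolated)
Conditions: t-BuLi (2.05 equiv), THF/Et2O, −100 → −78 °C; LiN(SiMe3)2 (2.5 equiv), −78 → −30 °C; 11 (1.1 equiv), −78 → 0 °C; AcOH, −78 °C
Reagents that add atoms: none
Why: Bromine–lithium exchange with t-BuLi at −100 °C, which should outrun attack on or deprotonation of the acetate, gives aryllithium 12, whose C4a carbanion adds to the neighbouring acetate carbonyl and collapses to phenoxide 13, a 1,3-O→C acyl shift (anionic ortho-Fries rearrangement) that makes C4–C4a. LiN(SiMe3)2 then turns the methyl ketone into dianion 14, whose C3 enolate carbon is acylated by 11 (Claisen-type C-acylation, in part through the ketene derived from 11) to make C3–C2, and any O-acylated ester should funnel to the same diketonate by Baker–Venkataraman acyl transfer. The closest known reaction types are the halogen–metal-exchange-induced anionic Fries rearrangement of ortho-bromophenyl esters and the acylation of ortho-hydroxyacetophenone polyanions with acid chlorides. No ring is closed and no stereocentre is formed here, since ring B closes only in step 8 by 6-exo-trig addition of O1 to the C2 ketone. The step needs regioselectivity for C4a over C6 and C8, which the bromine position and the intramolecular acyl delivery from O1 secure, and it needs mono-C-acylation, which the excess base secures by keeping the ketone enolised and the product as its unreactive diketonate.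

Step 8
Reactants: 15 1-[4-(benzyloxy)-2-hydroxy-6-(3-methylbutyl)phenyl]-4-[4-(benzyloxy)-2-oxo-2H-pyran-6-yl]butane-1,3-dione
Product: 17 rac-2,7-dihydroxy-2-[(4-hydroxy-2-oxo-2H-pyran-6-yl)methyl]-5-(3-methylbutyl)-2,3-dihydro-4H-chromen-4-one, via open-chain triol 16 (not isolated)
Conditions: H2 (1 atm), Pd/C (10 wt%), EtOAc, rt
Reagents that add atoms: none
Why: Hydrogenolysis of both benzyl ethers under neutral conditions should free triol 16, whose O1 adds to the C2 ketone (6-exo-trig hemiketalisation) without stereocontrol, so C2 is expected as a racemate.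

Step 9
Reactants: 17 rac-2,7-dihydroxy-2-[(4-hydroxy-2-oxo-2H-pyran-6-yl)methyl]-5-(3-methylbutyl)-2,3-dihydro-4H-chromen-4-one
Product: 18 (2R)-2,7-dihydroxy-2-[(4-hydroxy-2-oxo-2H-pyran-6-yl)methyl]-5-(3-methylbutyl)-2,3-dihydro-4H-chromen-4-one (target)
Conditions: preparative SFC, immobilised cellulose tris(3,5-dichlorophenylcarbamate) phase, CO2/i-PrOH, 10 °C
Reagents that add atoms: none
Why: Resolution by preparative chromatography on a chiral stationary phase under neutral, cold conditions should separate the enantiomers, so the (2R) configuration is fixed here by physical selection and meets no acid or base afterwards.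

Compound list
1 | 3,5-bis(benzyloxy)benzyl bromide | BrCc1cc(OCc2ccccc2)cc(OCc2ccccc2)c1 | starting material
2 | isobutylmagnesium bromide | CC(C)C[Mg]Br | starting material
3 | 1,3-bis(benzyloxy)-5-(3-methylbutyl)benzene | CC(C)CCc1cc(OCc2ccccc2)cc(OCc2ccccc2)c1 | intermediate
4 | sodium 3-(benzyloxy)-5-(3-methylbutyl)phenolate (not isolated) | [Na+].[O-]c1cc(CCC(C)C)cc(OCc2ccccc2)c1 | intermediate
5 | 3-(benzyloxy)-5-(3-methylbutyl)phenyl acetate | CC(=O)Oc1cc(CCC(C)C)cc(OCc2ccccc2)c1 | intermediate
6 | 5-(benzyloxy)-2-bromo-3-(3-methylbutyl)phenyl acetate | CC(=O)Oc1cc(OCc2ccccc2)cc(CCC(C)C)c1Br | intermediate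
7 | 4-hydroxy-6-methyl-2H-pyran-2-one | Cc1cc(O)cc(=O)o1 | starting material
8 | 4-(benzyloxy)-6-methyl-2H-pyran-2-one | Cc1cc(OCc2ccccc2)cc(=O)o1 | intermediate
9 | {[4-(benzyloxy)-2-oxo-2H-pyran-6-yl]methyl}lithium (not isolated) | [Li]Cc1cc(OCc2ccccc2)cc(=O)o1 | intermediate
10 | [4-(benzyloxy)-2-oxo-2H-pyran-6-yl]acetic acid | OC(=O)Cc1cc(OCc2ccccc2)cc(=O)o1 | intermediate
11 | [4-(benzyloxy)-2-oxo-2H-pyran-6-yl]acetyl chloride | ClC(=O)Cc1cc(OCc2ccccc2)cc(=O)o1 | intermediate
12 | [2-(acetyloxy)-4-(benzyloxy)-6-(3-methylbutyl)phenyl]lithium (not isolated) | CC(=O)Oc1cc(OCc2ccccc2)cc(CCC(C)C)c1[Li] | intermediate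
13 | lithium 2-acetyl-5-(benzyloxy)-3-(3-methylbutyl)phenolate (not isolated) | [Li+].[O-]c1cc(OCc2ccccc2)cc(CCC(C)C)c1C(C)=O | intermediate
14 | dilithium 5-(benzyloxy)-3-(3-methylbutyl)-2-(1-oxidoethenyl)phenolate (not isolated) | [Li+].[Li+].[O-]c1cc(OCc2ccccc2)cc(CCC(C)C)c1C([O-])=C | intermediate
15 | 1-[4-(benzyloxy)-2-hydroxy-6-(3-methylbutyl)phenyl]-4-[4-(benzyloxy)-2-oxo-2H-pyran-6-yl]butane-1,3-dione (open-chain form of a ring–chain pair) | CC(C)CCc1cc(OCc2ccccc2)cc(O)c1C(=O)CC(=O)Cc1cc(OCc2ccccc2)cc(=O)o1 | intermediate
16 | 1-[2,4-dihydroxy-6-(3-methylbutyl)phenyl]-4-(4-hydroxy-2-oxo-2H-pyran-6-yl)butane-1,3-dione (not isolated) | CC(C)CCc1cc(O)cc(O)c1C(=O)CC(=O)Cc1cc(O)cc(=O)o1 | intermediate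
17 | rac-2,7-dihydroxy-2-[(4-hydroxy-2-oxo-2H-pyran-6-yl)methyl]-5-(3-methylbutyl)-2,3-dihydro-4H-chromen-4-one | CC(C)CCc1cc(O)cc2c1C(=O)CC(O)(Cc1cc(O)cc(=O)o1)O2 | intermediate
18 | (2R)-2,7-dihydroxy-2-[(4-hydroxy-2-oxo-2H-pyran-6-yl)methyl]-5-(3-methylbutyl)-2,3-dihydro-4H-chromen-4-one | CC(C)CCc1cc(O)cc2c1C(=O)C[C@@](O)(Cc1cc(O)cc(=O)o1)O2 | target

Total step count: 9. Longest linear sequence: 6 steps (steps 1, 2, 3, 7, 8, 9; the pyrone branch through steps 4, 5, 6, 7, 8, 9 is equally long).

Steps most likely to fail

Step 7. Deprotonation of the acetate or addition to it may compete with the bromine–lithium exchange. In the second stage, proton transfer from the enolisable acid chloride to the enolate may outrun C-acylation and lead to ketene oligomers or to aldol closure towards a coumarin. The fallback sets out from 6 and 11, stays in one flask and comes back at 15. After the same exchange and acyl shift to 13, acid chloride 11 is added before any further base, so that the phenoxide is O-acylated to 2-acetyl-5-(benzyloxy)-3-(3-methylbutyl)phenyl [4-(benzyloxy)-2-oxo-2H-pyran-6-yl]acetate F1. MgBr2·OEt2 and i-Pr2NEt are then added, which should enolise only the chelated ketone (soft enolisation), and the acyl group moves from O1 to C3 in a Baker–Venkataraman rearrangement to give 15.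

Step 9. Ring–chain tautomerism of the hemiketal through open form 16 on the column or during evaporation may erode the enantiomeric purity. The fallback sets out from 17 and comes back at 18 by crystallisation-induced diastereomer transformation. Compound 17 is stirred with 1-phenylethylamine in i-PrOAc/heptane, using the enantiomer that crystallises with the (2R) hemiketal; the amine deprotonates the acidic pyrone hydroxyl and at the same time catalyses the ring–chain equilibrium, so the whole sample can drain into the less soluble salt, 1-phenylethylammonium 6-{[(2R)-2,7-dihydroxy-5-(3-methylbutyl)-4-oxo-3,4-dihydro-2H-chromen-2-yl]methyl}-2-oxo-2H-pyran-4-olate F2. The filtered salt is partitioned between cold aqueous citric acid and EtOAc to release 18.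

Step 3. Positional selectivity may be poor, with bromination ortho to the benzyloxy group instead of para. The fallback sets out from 3 and comes back at 6; the bromine is introduced while the two oxygens are still equivalent. NBS in MeCN on 3 should give 1,5-bis(benzyloxy)-2-bromo-3-(3-methylbutyl)benzene F3, since only the doubly oxygen-flanked carbon competes with the two equivalent para positions. NaSEt in DMF should then cleave preferentially the benzyl ether ortho to bromine, whose bromophenoxide is the better leaving group, to give 5-(benzyloxy)-2-bromo-3-(3-methylbutyl)phenol F4 (the isomeric phenol is removed by chromatography). Ac2O/pyridine returns to 6.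

Further compounds
F1 | step 7 | 2-acetyl-5-(benzyloxy)-3-(3-methylbutyl)phenyl [4-(benzyloxy)-2-oxo-2H-pyran-6-yl]acetate | CC(=O)c1c(CCC(C)C)cc(OCc2ccccc2)cc1OC(=O)Cc1cc(OCc2ccccc2)cc(=O)o1
F2 | step 9 | 1-phenylethylammonium 6-{[(2R)-2,7-dihydroxy-5-(3-methylbutyl)-4-oxo-3,4-dihydro-2H-chromen-2-yl]methyl}-2-oxo-2H-pyran-4-olate (the structure does not show the hand of the amine) | CC([NH3+])c1ccccc1.CC(C)CCc1cc(O)cc2c1C(=O)C[C@@](O)(Cc1cc([O-])cc(=O)o1)O2
F3 | step 3 | 1,5-bis(benzyloxy)-2-bromo-3-(3-methylbutyl)benzene | CC(C)CCc1cc(OCc2ccccc2)cc(OCc2ccccc2)c1Br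
F4 | step 3 | 5-(benzyloxy)-2-bromo-3-(3-methylbutyl)phenol | CC(C)CCc1cc(OCc2ccccc2)cc(O)c1Br
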